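**Retrosynthetic overview**

1. Target 30 ← methyl ester 29 ← pyranone 28 by closing ring A at C8–C8a. The strategy rests on C8a: in ring B it is the enol-ether carbon that lies β, through C4a, to both the C4 and the C5 carbonyl, so as an O,S-ketene acetal carbon it accepts the C8 enolate of the C7 ketone.
2. 28 ← hydroxy triketone 26 + CS2/MeI: CS2 becomes C8a, which is substituted twice, first by O1 (ring B, closed first) and then by C8 (ring A, closed last).
3. 26 ← ester 25 by O→C acyl shift (C4a–C5 bond); 25 ← quaternary keto acid 23 + hydroxy ketone 12 (C2 and C3 from methyl (R)-3-hydroxybutanoate).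
4. 23: C6–C7 by decarboxylative Claisen condensation of the (S)-half-ester of 3-phenylglutaric anhydride (C9) with a malonate that carries the cyclobutylmethyl group from (−)-verbenone. The quaternary C6 is set by a Fráter–Seebach prenylation steered by a temporary C7 carbinol (Noyori hydrogenation), which is then oxidised away.

Key step: step 19

Remark: atoms are numbered as in the chromene core of the target (O1, C2–C8a; C9 is the benzylic carbon); CbCH2 stands for [(1R,3S)-2,2-dimethyl-3-(prop-1-en-2-yl)cyclobutyl]methyl and prenyl for 3-methylbut-2-en-1-yl.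
Assumption: quinidine is taken to deliver the (S)-half-ester 14 in step 10; if the sign of rotation of 14 shows the opposite sense, quinine replaces it and nothing else changes.

**Route**

Step 1
Reactants: 1 (1S,5S)-(−)-verbenone
Product: 2 (1S,3R)-3-acetyl-2,2-dimethylcyclobutane-1-carboxylic acid (cis-pinononic acid)
Conditions: RuCl3·xH2O (2 mol %), NaIO4 (4.2 equiv), MeCN/EtOAc/H2O, 0 °C → rt
Reagents that add atoms: sodium periodate, [Na+].[O-]I(=O)(=O)=O
Why: RuO4-mediated oxidative cleavage (RuO4 formed catalytically from RuCl3 and NaIO4) cuts the enone C=C bond, the α-keto acid formed loses one carbon as CO2, and the two ring stereocentres are carried over unchanged as the cis keto acid.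

Step 2
Reactants: 2 (1S,3R)-3-acetyl-2,2-dimethylcyclobutane-1-carboxylic acid
Product: 3 (1S,3S)-2,2-dimethyl-3-(prop-1-en-2-yl)cyclobutane-1-carboxylic acid
Conditions: Ph3PCH3Br (2.5 equiv), KOtBu (3.4 equiv), THF, 0 °C → rt; 1 M HCl, 0 °C
Reagents that add atoms: methyltriphenylphosphonium bromide, C[P+](c1ccccc1)(c1ccccc1)c1ccccc1.[Br-]
Why: Wittig methylenation of the methyl ketone in the presence of the carboxylate; the cis-1,3 arrangement is the more stable one on the puckered cyclobutane, so transient enolisation next to the acetyl group should not erode it.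

Step 3
Reactants: 3 (1S,3S)-2,2-dimethyl-3-(prop-1-en-2-yl)cyclobutane-1-carboxylic acid
Product: 4 [(1S,3S)-2,2-dimethyl-3-(prop-1-en-2-yl)cyclobutyl]methanol
Conditions: LiAlH4 (1.5 equiv), THF, 0 → 40 °C; H2O then 15 % aq. NaOH
Reagents that add atoms: none
Why: hydride reduction of the carboxylic acid to the primary alcohol, to which the isolated 1,1-disubstituted alkene is inert.

Step 4
Reactants: 4 [(1S,3S)-2,2-dimethyl-3-(prop-1-en-2-yl)cyclobutyl]methanol
Product: 5 (1S,3S)-1-(iodomethyl)-2,2-dimethyl-3-(prop-1-en-2-yl)cyclobutane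
Conditions: I2 (1.3 equiv), PPh3 (1.3 equiv), imidazole (1.5 equiv), CH2Cl2, 0 °C → rt, dark
Reagents that add atoms: iodine, II
Why: Appel-type iodination by SN2 displacement of the oxyphosphonium group at the primary carbon under buffered conditions that avoid cationic ring expansion.

Step 5
Reactants: 5 (1S,3S)-1-(iodomethyl)-2,2-dimethyl-3-(prop-1-en-2-yl)cyclobutane; 6 tert-butyl methyl propanedioate
Product: 7 1-tert-butyl 3-methyl 2-(CbCH2)propanedioate (C2 epimers)
Conditions: 6 (1.5 equiv), NaH (1.4 equiv), DMF, 0 °C; then 5, 65 °C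
Reagents that add atoms: none
Why: malonic ester alkylation, an SN2 reaction of the soft sodium malonate on the β-branched primary iodide that needs heat but has no competing pathway; excess malonate suppresses dialkylation.

Step 6
Reactants: 7 1-tert-butyl 3-methyl 2-(CbCH2)propanedioate
Product: 8 3-tert-butoxy-2-(CbCH2)-3-oxopropanoic acid (C2 epimers)
Conditions: KOH (1.05 equiv), MeOH/H2O, 0 °C → rt; 1 M HCl to pH 3, 0 °C
Reagents that add atoms: potassium hydroxide, [K+].[OH-]
Why: chemoselective saponification, in which hydroxide attacks the methyl ester while the tert-butyl ester is shielded, gives the malonic half-ester needed for the decarboxylative Claisen condensation.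

Step 7
Reactants: 9 methyl (R)-3-hydroxybutanoate
Product: 10 methyl (2R,3R)-3-hydroxy-2-methylbutanoate
Conditions: LiN(i-Pr)2 (2.2 equiv), THF, −78 → −20 °C; MeI (1.3 equiv), DMPU, −78 → 0 °C
Reagents that add atoms: iodomethane, CI
Why: Fráter–Seebach alkylation, in which the Li-chelated alkoxide–enolate dianion is methylated on the face anti to the C3 methyl group, which sets the anti (2R,3R) relationship that becomes C3/C2 of ring B.

Step 8
Reactants: 10 methyl (2R,3R)-3-hydroxy-2-methylbutanoate
Product: 11 (2R,3R)-3-hydroxy-N-methoxy-N,2-dimethylbutanamide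
Conditions: MeNH(OMe)·HCl (2.5 equiv), i-PrMgCl (6 equiv), THF, −20 → 0 °C
Reagents that add atoms: N,O-dimethylhydroxylamine hydrochloride, CNOC.Cl
Why: aminolysis of the ester by ClMgN(OMe)Me (Weinreb amide formation) with the hydroxyl carried as its magnesium alkoxide; the low temperature should prevent epimerisation at C2.

Step 9
Reactants: 11 (2R,3R)-3-hydroxy-N-methoxy-N,2-dimethylbutanamide
Product: 12 (3R,4R)-4-hydroxy-3-methylpentan-2-one
Conditions: MeMgBr (3 equiv), THF, −78 → 0 °C; aq. NH4Cl, 0 °C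
Reagents that add atoms: methylmagnesium bromide, C[Mg]Br
Why: Weinreb ketone synthesis, in which the chelated tetrahedral adduct stops the Grignard addition at the ketone stage and collapses only on quench, so the β-hydroxy methyl ketone should be released without retro-aldol cleavage or epimerisation.

Step 10
Reactants: 13 3-phenylglutaric anhydride
Product: 14 (3S)-5-methoxy-5-oxo-3-phenylpentanoic acid
Conditions: MeOH (5 equiv), quinidine (1.1 equiv), toluene, −55 °C; 1 M HCl wash (alkaloid recovered)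
Reagents that add atoms: methanol, CO
Why: alkaloid-mediated desymmetrising methanolysis of the prochiral anhydride, in which the chiral base delivers methanol to one of the two enantiotopic carbonyl groups and thereby sets C9.

Step 11
Reactants: 14 (3S)-5-methoxy-5-oxo-3-phenylpentanoic acid; 8 3-tert-butoxy-2-(CbCH2)-3-oxopropanoic acid
Product: 16 1-tert-butyl 7-methyl (2RS,5S)-2-(CbCH2)-3-oxo-5-phenylheptanedioate, via acyl imidazolide 15 (not isolated)
Conditions: 14, (imidazol-1-yl)2CO (1.1 equiv), THF, rt; then 8 (1.5 equiv), MgCl2 (1.6 equiv), Et3N (3.2 equiv), MeCN, rt → 40 °C; aq. citric acid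
Reagents that add atoms: 1,1′-carbonyldiimidazole, O=C(n1ccnc1)n1ccnc1 (imidazolyl group of intermediate 15 only)
Why: Masamune–Brooks decarboxylative Claisen condensation, in which the magnesium enolate of half-ester 8 is C-acylated by the imidazolide and loses CO2 to form the C6–C7 bond; C6 arises as an epimer mixture, which does not matter because it is enolised in step 13.

Step 12
Reactants: 16 1-tert-butyl 7-methyl (2RS,5S)-2-(CbCH2)-3-oxo-5-phenylheptanedioate
Product: 18 lithium (3S,5R,6RS)-7-tert-butoxy-6-(CbCH2)-5-hydroxy-7-oxo-3-phenylheptanoate, via hydroxy diester 17 (not isolated)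
Conditions: H2 (10 atm), RuCl2[(R)-BINAP] (1 mol %), MeOH, 50 °C; then LiOH·H2O (1.05 equiv), THF/H2O, 0 °C; lyophilise
Reagents that add atoms: lithium hydroxide, [Li+].[OH-]
Why: Noyori asymmetric hydrogenation, in which RuCl2[(R)-BINAP] reduces the ketone in the sense known for acetoacetates and sets the C7 carbinol (R) whatever the labile C6 configuration, and which at low pressure should spare the unconjugated alkene; LiOH then cleaves only the unhindered methyl ester (or the δ-lactone formed from it), so the distal carboxyl becomes a carboxylate that cannot be enolised in step 13.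

Step 13
Reactants: 18 lithium (3S,5R,6RS)-7-tert-butoxy-6-(CbCH2)-5-hydroxy-7-oxo-3-phenylheptanoate
Product: 20 1-tert-butyl 7-methyl (2S,3R,5S)-2-(CbCH2)-3-hydroxy-2-prenyl-5-phenylheptanedioate, via hydroxy acid 19 (not isolated)
Conditions: LiN(i-Pr)2 (2.4 equiv), THF/DMPU, −78 → −20 °C; prenyl bromide (1.3 equiv), −78 → −10 °C; pH 5 NaH2PO4 buffer, 0 °C; then Me3SiCHN2, toluene/MeOH, 0 °C
Reagents that add atoms: 1-bromo-3-methylbut-2-ene, CC(C)=CCBr; (trimethylsilyl)diazomethane, C[Si](C)(C)C=[N+]=[N-]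
Why: Fráter–Seebach alkylation of an α-substituted β-hydroxy ester, in which the Li chelate between the C7 alkoxide and the ester enolate fixes the enolate geometry and prenyl bromide enters anti to the C8 chain, which sets the quaternary C6 in the configuration of the target; the carboxylate is not α-deprotonated below −20 °C and is re-esterified before the δ-hydroxy acid can lactonise.

Step 14
Reactants: 20 1-tert-butyl 7-methyl (2S,3R,5S)-2-(CbCH2)-3-hydroxy-2-prenyl-5-phenylheptanedioate
Product: 21 1-tert-butyl 7-methyl (2S,5S)-2-(CbCH2)-2-prenyl-3-oxo-5-phenylheptanedioate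
Conditions: Dess–Martin periodinane (1.5 equiv), NaHCO3, CH2Cl2, 0 °C → rt
Reagents that add atoms: none
Why: Dess–Martin oxidation of the hindered secondary alcohol removes the auxiliary stereocentre at C7 and gives the C7 ketone next to the now non-enolisable C6.

Step 15
Reactants: 21 1-tert-butyl 7-methyl (2S,5S)-2-(CbCH2)-2-prenyl-3-oxo-5-phenylheptanedioate
Product: 23 (2S,5S)-2-(CbCH2)-7-methoxy-2-prenyl-3,7-dioxo-5-phenylheptanoic acid, via bis-silyl intermediate 22 (not isolated)
Conditions: Me3SiOTf (3 equiv), 2,6-lutidine (4 equiv), CH2Cl2, 0 °C; then pH 4 citrate buffer/THF, 0 °C; acid used at once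
Reagents that add atoms: trimethylsilyl trifluoromethanesulfonate, C[Si](C)(C)OS(=O)(=O)C(F)(F)F (silyl groups of intermediate 22 only)
Why: silyl-triflate-mediated cleavage of the tert-butyl ester (loss of isobutene from the O-silylated ester) under buffered, non-protic conditions that spare the prenyl and isopropenyl groups; mild hydrolysis of the silyl ester and of the silyl enol ether expected at the C7 ketone frees the β-keto acid, which is kept cold because it can decarboxylate.

Step 16
Reactants: 23 (2S,5S)-2-(CbCH2)-7-methoxy-2-prenyl-3,7-dioxo-5-phenylheptanoic acid; 12 (3R,4R)-4-hydroxy-3-methylpentan-2-one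
Product: 25 7-methyl 1-[(2R,3R)-3-methyl-4-oxopentan-2-yl] (2S,5S)-2-(CbCH2)-2-prenyl-3-oxo-5-phenylheptanedioate, via acid chloride 24 (not isolated)
Conditions: 1-chloro-N,N,2-trimethylprop-1-en-1-amine (1.3 equiv), CH2Cl2, 0 °C; then 12 (1.5 equiv), pyridine, DMAP (0.2 equiv), 0 → 35 °C
Reagents that add atoms: 1-chloro-N,N,2-trimethylprop-1-en-1-amine, CC(C)=C(Cl)N(C)C (chlorine of intermediate 24 only)
Why: acid chloride formation under neutral conditions with the α-chloroenamine, followed by DMAP-catalysed acylation of the secondary alcohol through the acylpyridinium ion; no stereocentre is touched and pyridine is too weak a base to trigger β-elimination of the new ester.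

Step 17
Reactants: 25 7-methyl 1-[(2R,3R)-3-methyl-4-oxopentan-2-yl] (2S,5S)-2-(CbCH2)-2-prenyl-3-oxo-5-phenylheptanedioate
Product: 26 methyl (3S,6S,10R,11R)-6-(CbCH2)-11-hydroxy-10-methyl-6-prenyl-5,7,9-trioxo-3-phenyldodecanoate
Conditions: LiN(SiMe3)2 (3.2 equiv), THF, −78 → −30 °C; AcOH, −78 °C; crude product taken on directly
Reagents that add atoms: none
Why: Baker–Venkataraman-type O→C acyl migration (intramolecular Claisen condensation), in which the kinetic methyl enolate at C4a attacks the ester carbonyl C5 through a six-membered transition state and the C2 alkoxide is expelled, forming the C4a–C5 bond; excess base also enolises C8 without consequence and the β-diketonate is the thermodynamic sink.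

Step 18
Reactants: 26 methyl (3S,6S,10R,11R)-6-(CbCH2)-11-hydroxy-10-methyl-6-prenyl-5,7,9-trioxo-3-phenyldodecanoate
Product: 28 methyl (3S,6S)-6-(CbCH2)-7-[(2R,3R)-2,3-dimethyl-6-(methylsulfanyl)-4-oxo-3,4-dihydro-2H-pyran-5-yl]-6-prenyl-5,7-dioxo-3-phenylheptanoate, via ketene dithioacetal 27 (not isolated)
Conditions: K2CO3 (3 equiv), CS2 (1.5 equiv), DMF, 0 °C; MeI (2.1 equiv), 0 °C → rt; then 45 °C
Reagents that add atoms: carbon disulfide, S=C=S; iodomethane, CI
Why: ketene dithioacetal formation at the 1,3-diketone carbon C4a (carbonate base, CS2, double S-methylation) followed by intramolecular addition–elimination of the C2 hydroxyl at the new carbon C8a (6-endo-trig oxa-Michael addition, loss of methanethiolate), which closes ring B with retention at C2.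

Step 19
Reactants: 28 methyl (3S,6S)-6-(CbCH2)-7-[(2R,3R)-2,3-dimethyl-6-(methylsulfanyl)-4-oxo-3,4-dihydro-2H-pyran-5-yl]-6-prenyl-5,7-dioxo-3-phenylheptanoate
Product: 29 methyl (3S)-3-[(2R,3R,6R)-6-(CbCH2)-5-hydroxy-2,3-dimethyl-6-prenyl-4,7-dioxo-3,4,6,7-tetrahydro-2H-chromen-8-yl]-3-phenylpropanoate
Conditions: LiN(SiMe3)2 (2.5 equiv), THF, −78 → 0 °C; aq. NH4Cl
Reagents that add atoms: none
Why: LiN(SiMe3)2 removes a proton from C8, the only enolisable position beside the C7 ketone because C6 is quaternary, and the enolate adds through carbon to C8a of the O,S-ketene acetal while the C4 and C5 carbonyls take up the charge; loss of methanethiolate restores the C4a=C8a bond, and a second equivalent of base turns the new β-triketone array into its delocalised enolate, which is protonated on work-up to the C5 enol. The closest known reaction type is the carbanion addition–elimination (vinylic substitution) on α-oxo ketene dithioacetals and their O,S analogues that underlies enolate annulations to cyclohexenones and phenols. Ring A closes by a 6-endo-trig addition (enolendo for the nucleophile) followed by elimination, the ring-forming bond being C8–C8a. No stereocentre is created, since C8 ends sp2, and C2, C3, C6 and C9 are not part of any enolate that persists. The step needs C8 to be deprotonated rather than C3 or the ester α-carbon, the enolate to react through carbon rather than oxygen, and C8a rather than the C4 carbonyl to be attacked. The simple ketone is the most acidic site kinetically, the lithium counter-ion in THF favours C-attack at the soft vinylogous position, and the aldol at C4 is reversible whereas thiolate loss and formation of the stabilised enolate are not.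

Step 20
Reactants: 29 methyl (3S)-3-[(2R,3R,6R)-6-(CbCH2)-5-hydroxy-2,3-dimethyl-6-prenyl-4,7-dioxo-3,4,6,7-tetrahydro-2H-chromen-8-yl]-3-phenylpropanoate
Product: 30 (3S)-3-[(2R,3R,6R)-6-(CbCH2)-5-hydroxy-2,3-dimethyl-6-prenyl-4,7-dioxo-3,4,6,7-tetrahydro-2H-chromen-8-yl]-3-phenylpropanoic acid (CNP0103716.3)
Conditions: LiOH·H2O (4 equiv), THF/MeOH/H2O, 0 °C → rt; 1 M HCl to pH 3, 0 °C
Reagents that add atoms: lithium hydroxide, [Li+].[OH-]
Why: saponification of the methyl ester, during which the bicyclic core is present as its delocalised enolate and is thereby protected from retro-Claisen cleavage and from epimerisation at C3; cold acidification returns the enol acid.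

**Compound list**

1 | (1S,5S)-(−)-verbenone | CC(=CC2=O)[C@@H]1C[C@H]2C1(C)C | starting material
2 | (1S,3R)-3-acetyl-2,2-dimethylcyclobutane-1-carboxylic acid | CC(=O)[C@@H]1C[C@H](C(=O)O)C1(C)C | intermediate
3 | (1S,3S)-2,2-dimethyl-3-(prop-1-en-2-yl)cyclobutane-1-carboxylic acid | C=C(C)[C@@H]1C[C@H](C(=O)O)C1(C)C | intermediate
4 | [(1S,3S)-2,2-dimethyl-3-(prop-1-en-2-yl)cyclobutyl]methanol | C=C(C)[C@@H]1C[C@H](CO)C1(C)C | intermediate
5 | (1S,3S)-1-(iodomethyl)-2,2-dimethyl-3-(prop-1-en-2-yl)cyclobutane | C=C(C)[C@@H]1C[C@H](CI)C1(C)C | intermediate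
6 | tert-butyl methyl propanedioate | COC(=O)CC(=O)OC(C)(C)C | starting material
7 | 1-tert-butyl 3-methyl 2-{[(1R,3S)-2,2-dimethyl-3-(prop-1-en-2-yl)cyclobutyl]methyl}propanedioate (C2 epimers) | COC(=O)C(C[C@H]1C[C@@H](C(C)=C)C1(C)C)C(=O)OC(C)(C)C | intermediate
8 | 3-tert-butoxy-2-{[(1R,3S)-2,2-dimethyl-3-(prop-1-en-2-yl)cyclobutyl]methyl}-3-oxopropanoic acid (C2 epimers) | OC(=O)C(C[C@H]1C[C@@H](C(C)=C)C1(C)C)C(=O)OC(C)(C)C | intermediate
9 | methyl (R)-3-hydroxybutanoate | C[C@@H](O)CC(=O)OC | starting material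
10 | methyl (2R,3R)-3-hydroxy-2-methylbutanoate | C[C@@H](O)[C@@H](C)C(=O)OC | intermediate
11 | (2R,3R)-3-hydroxy-N-methoxy-N,2-dimethylbutanamide | C[C@@H](O)[C@@H](C)C(=O)N(C)OC | intermediate
12 | (3R,4R)-4-hydroxy-3-methylpentan-2-one | C[C@@H](O)[C@@H](C)C(C)=O | intermediate
13 | 3-phenylglutaric anhydride | O=C1CC(c2ccccc2)CC(=O)O1 | starting material
14 | (3S)-5-methoxy-5-oxo-3-phenylpentanoic acid | OC(=O)C[C@@H](CC(=O)OC)c1ccccc1 | intermediate
15 | methyl (3S)-5-(1H-imidazol-1-yl)-5-oxo-3-phenylpentanoate | COC(=O)C[C@@H](c1ccccc1)CC(=O)n1ccnc1 | intermediate (not isolated)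
16 | 1-tert-butyl 7-methyl (2RS,5S)-2-(CbCH2)-3-oxo-5-phenylheptanedioate | CC(C)(C)OC(=O)C(C[C@H]1C[C@@H](C(C)=C)C1(C)C)C(=O)C[C@@H](CC(=O)OC)c1ccccc1 | intermediate
17 | 1-tert-butyl 7-methyl (2RS,3R,5S)-2-(CbCH2)-3-hydroxy-5-phenylheptanedioate | CC(C)(C)OC(=O)C(C[C@H]1C[C@@H](C(C)=C)C1(C)C)[C@H](O)C[C@@H](CC(=O)OC)c1ccccc1 | intermediate (not isolated)
18 | lithium (3S,5R,6RS)-7-tert-butoxy-6-(CbCH2)-5-hydroxy-7-oxo-3-phenylheptanoate | [Li+].[O-]C(=O)C[C@@H](c1ccccc1)C[C@@H](O)C(C[C@H]1C[C@@H](C(C)=C)C1(C)C)C(=O)OC(C)(C)C | intermediate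
19 | (3S,5R,6S)-7-tert-butoxy-6-(CbCH2)-5-hydroxy-6-prenyl-7-oxo-3-phenylheptanoic acid | OC(=O)C[C@@H](c1ccccc1)C[C@@H](O)[C@@](C[C@H]1C[C@@H](C(C)=C)C1(C)C)(CC=C(C)C)C(=O)OC(C)(C)C | intermediate (not isolated)
20 | 1-tert-butyl 7-methyl (2S,3R,5S)-2-(CbCH2)-3-hydroxy-2-prenyl-5-phenylheptanedioate | COC(=O)C[C@@H](c1ccccc1)C[C@@H](O)[C@@](C[C@H]1C[C@@H](C(C)=C)C1(C)C)(CC=C(C)C)C(=O)OC(C)(C)C | intermediate
21 | 1-tert-butyl 7-methyl (2S,5S)-2-(CbCH2)-2-prenyl-3-oxo-5-phenylheptanedioate | COC(=O)C[C@@H](c1ccccc1)CC(=O)[C@@](C[C@H]1C[C@@H](C(C)=C)C1(C)C)(CC=C(C)C)C(=O)OC(C)(C)C | intermediate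
22 | bis(trimethylsilyl) derivative of 23 (trimethylsilyl ester; C7 ketone as its trimethylsilyl enol ether towards C8, alkene geometry not defined) | COC(=O)C[C@@H](c1ccccc1)C=C(O[Si](C)(C)C)[C@@](C[C@H]1C[C@@H](C(C)=C)C1(C)C)(CC=C(C)C)C(=O)O[Si](C)(C)C | intermediate (not isolated)
23 | (2S,5S)-2-(CbCH2)-7-methoxy-2-prenyl-3,7-dioxo-5-phenylheptanoic acid | COC(=O)C[C@@H](c1ccccc1)CC(=O)[C@@](C[C@H]1C[C@@H](C(C)=C)C1(C)C)(CC=C(C)C)C(=O)O | intermediate
24 | methyl (3S,6S)-7-chloro-6-(CbCH2)-6-prenyl-5,7-dioxo-3-phenylheptanoate | COC(=O)C[C@@H](c1ccccc1)CC(=O)[C@@](C[C@H]1C[C@@H](C(C)=C)C1(C)C)(CC=C(C)C)C(Cl)=O | intermediate (not isolated)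
25 | 7-methyl 1-[(2R,3R)-3-methyl-4-oxopentan-2-yl] (2S,5S)-2-(CbCH2)-2-prenyl-3-oxo-5-phenylheptanedioate | COC(=O)C[C@@H](c1ccccc1)CC(=O)[C@@](C[C@H]1C[C@@H](C(C)=C)C1(C)C)(CC=C(C)C)C(=O)O[C@H](C)[C@@H](C)C(C)=O | intermediate
26 | methyl (3S,6S,10R,11R)-6-(CbCH2)-11-hydroxy-10-methyl-6-prenyl-5,7,9-trioxo-3-phenyldodecanoate | COC(=O)C[C@@H](c1ccccc1)CC(=O)[C@@](C[C@H]1C[C@@H](C(C)=C)C1(C)C)(CC=C(C)C)C(=O)CC(=O)[C@H](C)[C@@H](C)O | intermediate
27 | methyl (3S,6S,10R,11R)-8-[bis(methylsulfanyl)methylidene]-6-(CbCH2)-11-hydroxy-10-methyl-6-prenyl-5,7,9-trioxo-3-phenyldodecanoate | COC(=O)C[C@@H](c1ccccc1)CC(=O)[C@@](C[C@H]1C[C@@H](C(C)=C)C1(C)C)(CC=C(C)C)C(=O)C(=C(SC)SC)C(=O)[C@H](C)[C@@H](C)O | intermediate (not isolated)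
28 | methyl (3S,6S)-6-(CbCH2)-7-[(2R,3R)-2,3-dimethyl-6-(methylsulfanyl)-4-oxo-3,4-dihydro-2H-pyran-5-yl]-6-prenyl-5,7-dioxo-3-phenylheptanoate | CSC1=C(C(=O)[C@@](CC=C(C)C)(C[C@H]2C[C@@H](C(C)=C)C2(C)C)C(=O)C[C@@H](CC(=O)OC)c2ccccc2)C(=O)[C@H](C)[C@@H](C)O1 | intermediate
29 | methyl (3S)-3-[(2R,3R,6R)-6-(CbCH2)-5-hydroxy-2,3-dimethyl-6-prenyl-4,7-dioxo-3,4,6,7-tetrahydro-2H-chromen-8-yl]-3-phenylpropanoate | C=C(C)[C@@H]1C[C@H](C[C@@]2(CC=C(C)C)C(=O)C([C@@H](CC(=O)OC)c3ccccc3)=C3O[C@H](C)[C@@H](C)C(=O)C3=C2O)C1(C)C | intermediate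
30 | (3S)-3-[(2R,3R,6R)-6-(CbCH2)-5-hydroxy-2,3-dimethyl-6-prenyl-4,7-dioxo-3,4,6,7-tetrahydro-2H-chromen-8-yl]-3-phenylpropanoic acid | C=C(C)[C@@H]1C[C@H](C[C@@]2(CC=C(C)C)C(=O)C([C@@H](CC(=O)O)c3ccccc3)=C3O[C@H](C)[C@@H](C)C(=O)C3=C2O)C1(C)C | target

**Step count**

Total: 20 steps. Longest linear sequence: 16 steps (steps 1–6 and 11–20).

**Steps most likely to fail, with fallbacks**

Step 13. The trianion may alkylate slowly or unselectively: proton transfer to other sites, poor solubility, or weak facial discrimination in the second alkylation would lower the diastereomeric purity at C6. The hydrogenation before it may also touch the isopropenyl group. The fallback sets out from β-keto ester 16 and returns at keto diester 21. Compound 16 is condensed with tert-butyl L-valinate (cat. BF3·OEt2, benzene, reflux with water removal) to the chiral enamino ester 1-tert-butyl 7-methyl (5S)-3-{[(2S)-1-tert-butoxy-3-methyl-1-oxobutan-2-yl]amino}-2-(CbCH2)-5-phenylhept-2-enedioate F1. N-Lithiation with LiN(i-Pr)2 in toluene and prenylation at −78 → −20 °C follow; of the two co-solvents THF and HMPA, which give opposite faces with this auxiliary, the one that leads to the (2S) configuration is used. Hydrolysis with aqueous citric acid should then give 21 directly. This auxiliary-controlled alkylation of lithiated enamino esters is an established way to α,α-dialkyl β-keto esters and needs neither the carbinol at C7 nor the carboxylate.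

Step 17. The acyl transfer may be outrun by β-elimination of the carboxylate through the C3 enolate, or may stall because the ester carbonyl is shielded; the hindered esterification before it may also be slow. The fallback sets out from acid chloride 24 and hydroxy ketone 12 and returns at ketene dithioacetal 27. Ketone 12 is silylated (t-BuMe2SiCl, imidazole, DMF) to (3R,4R)-4-[(tert-butyldimethylsilyl)oxy]-3-methylpentan-2-one F2. Soft enolisation of F2 (MgBr2·OEt2, i-Pr2NEt, CH2Cl2) and intermolecular C-acylation with 24 should give methyl (3S,6S,10R,11R)-11-[(tert-butyldimethylsilyl)oxy]-6-(CbCH2)-10-methyl-6-prenyl-5,7,9-trioxo-3-phenyldodecanoate F3. K2CO3/CS2/MeI in DMF converts F3 into methyl (3S,6S,10R,11R)-8-[bis(methylsulfanyl)methylidene]-11-[(tert-butyldimethylsilyl)oxy]-6-(CbCH2)-10-methyl-6-prenyl-5,7,9-trioxo-3-phenyldodecanoate F4. HF·pyridine in THF then frees the C2 hydroxyl to give 27, which is cyclised to 28 with K2CO3 as in step 18.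

Step 19. The enolate may attack through oxygen, may add reversibly to the C4 carbonyl without going on, or ring B may open by β-elimination from a C3 enolate before the substitution takes place. The fallback sets out from 28 and returns at 29. Compound 28 is oxidised at sulfur (NaIO4, MeOH/H2O, 0 °C → rt) to the sulfoxide methyl (3S,6S)-6-(CbCH2)-7-[(2R,3R)-2,3-dimethyl-6-(methylsulfinyl)-4-oxo-3,4-dihydro-2H-pyran-5-yl]-6-prenyl-5,7-dioxo-3-phenylheptanoate F5. With the more electrophilic acceptor and the better leaving group, the cyclisation is then run under mild amine-base enolisation (DBU, MeCN, 0 °C), which should give 29 by addition–elimination on the β-sulfinyl enone.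

**Further compounds**

F1 | step 13 | 1-tert-butyl 7-methyl (5S)-3-{[(2S)-1-tert-butoxy-3-methyl-1-oxobutan-2-yl]amino}-2-(CbCH2)-5-phenylhept-2-enedioate | COC(=O)C[C@@H](c1ccccc1)CC(N[C@@H](C(C)C)C(=O)OC(C)(C)C)=C(C[C@H]1C[C@@H](C(C)=C)C1(C)C)C(=O)OC(C)(C)C
F2 | step 17 | (3R,4R)-4-[(tert-butyldimethylsilyl)oxy]-3-methylpentan-2-one | C[C@@H](O[Si](C)(C)C(C)(C)C)[C@@H](C)C(C)=O
F3 | step 17 | methyl (3S,6S,10R,11R)-11-[(tert-butyldimethylsilyl)oxy]-6-(CbCH2)-10-methyl-6-prenyl-5,7,9-trioxo-3-phenyldodecanoate | COC(=O)C[C@@H](c1ccccc1)CC(=O)[C@@](C[C@H]1C[C@@H](C(C)=C)C1(C)C)(CC=C(C)C)C(=O)CC(=O)[C@H](C)[C@@H](C)O[Si](C)(C)C(C)(C)C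
F4 | step 17 | methyl (3S,6S,10R,11R)-8-[bis(methylsulfanyl)methylidene]-11-[(tert-butyldimethylsilyl)oxy]-6-(CbCH2)-10-methyl-6-prenyl-5,7,9-trioxo-3-phenyldodecanoate | COC(=O)C[C@@H](c1ccccc1)CC(=O)[C@@](C[C@H]1C[C@@H](C(C)=C)C1(C)C)(CC=C(C)C)C(=O)C(=C(SC)SC)C(=O)[C@H](C)[C@@H](C)O[Si](C)(C)C(C)(C)C
F5 | step 19 | methyl (3S,6S)-6-(CbCH2)-7-[(2R,3R)-2,3-dimethyl-6-(methylsulfinyl)-4-oxo-3,4-dihydro-2H-pyran-5-yl]-6-prenyl-5,7-dioxo-3-phenylheptanoate (sulfur epimers) | CS(=O)C1=C(C(=O)[C@@](CC=C(C)C)(C[C@H]2C[C@@H](C(C)=C)C2(C)C)C(=O)C[C@@H](CC(=O)OC)c2ccccc2)C(=O)[C@H](C)[C@@H](C)O1
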